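The route rests on cutting the bond between C5 of the benzene ring of the dihydrobenzofuran and the benzylic CH2 of the feruloyloxypropyl chain. Two features are exploited. The OCH2CH2CH2–aryl unit is a hydroborated allyl ester, and C5, para to ring oxygen O1, can carry a bromine bought with 4-bromoguaiacol. In one flask 9-BBN masks the phenol of allyl ferulate as a borinate and adds to its only terminal alkene. B-alkyl Suzuki–Miyaura coupling with the unprotected, enantiopure bromodihydrobenzofuran then gives the target itself, ester in place. C2 comes from an asymmetric Rh-carbene C–H insertion, C3 from epimerisation to the trans ester.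

Key step: step 8

Assumption: Rh2(S-PTTL)4 is taken to give the 2R cis insertion product, by analogy with closely related 2-(benzyloxy)aryl diazoacetates. If the sense proves opposite, the mirror-image catalyst Rh2(R-PTTL)4 is used with no other change.

Step 1
Reactants: 1 (E)-ferulic acid; 2 allyl bromide
Product: 3 allyl (E)-ferulate
Conditions: KHCO3 (1.2 equiv), DMF, rt
Reagents that add atoms: none
Why: Bicarbonate ionises only the carboxylic acid and not the phenol, so SN2 O-alkylation of the carboxylate gives the ester chemoselectively and leaves the E-alkene untouched.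

Step 2
Reactants: 4 vanillyl alcohol
Product: 5 4-(hydroxymethyl)-2-methoxyphenyl pivalate
Conditions: NaOH (1.05 equiv), H2O–THF, 0 °C; PivCl (1.05 equiv)
Reagents that add atoms: pivaloyl chloride, CC(C)(C)C(=O)Cl
Why: Schotten–Baumann acylation, in which one equivalent of hydroxide ionises only the phenol and the phenoxide outcompetes the neutral benzylic alcohol for the hindered acyl chloride.

Step 3
Reactants: 6 4-bromo-2-methoxyphenol
Product: 7 4-bromo-2-iodo-6-methoxyphenol
Conditions: NIS (1.05 equiv), cat. p-TsOH, MeCN, rt
Reagents that add atoms: N-iodosuccinimide, O=C1CCC(=O)N1I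
Why: Electrophilic aromatic iodination, in which the hydroxyl group is the strongest donor and, with its para position blocked by bromine, directs iodine to its free ortho position.

Step 4
Reactants: 5 4-(hydroxymethyl)-2-methoxyphenyl pivalate; 7 4-bromo-2-iodo-6-methoxyphenol
Product: 8 4-[(4-bromo-2-iodo-6-methoxyphenoxy)methyl]-2-methoxyphenyl pivalate
Conditions: PPh3, DIAD, THF, 0 °C to rt
Reagents that add atoms: none
Why: Mitsunobu etherification, in which the acidic phenol displaces the primary benzylic oxyphosphonium ion under neutral conditions that spare the aryl pivalate and both halogens.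

Step 5
Reactants: 8 aryl iodide; 9 ethyl diazoacetate
Product: 10 ethyl 2-[5-bromo-3-methoxy-2-{[3-methoxy-4-(pivaloyloxy)phenyl]methoxy}phenyl]-2-diazoacetate
Conditions: Pd(PPh3)4 (5 mol %), Ag2CO3 (0.5 equiv), Et3N, toluene, rt
Reagents that add atoms: none
Why: Pd(0)-catalysed cross-coupling of an aryl iodide with the C–H bond of a diazoacetate with retention of the diazo group, where oxidative addition at rt occurs only at C–I and C–Br is kept for step 8.

Step 6
Reactants: 10 aryl diazoacetate
Product: 12 ethyl (2R,3R)-5-bromo-7-methoxy-2-[3-methoxy-4-(pivaloyloxy)phenyl]-2,3-dihydrobenzofuran-3-carboxylate (trans), via cis ester 11 (not isolated)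
Conditions: Rh2(S-PTTL)4 (1 mol %), toluene, −60 °C; then dry DBU (2 equiv), 60 °C; recrystallisation
Reagents that add atoms: none
Why: Intramolecular 1,5 C–H insertion of a donor/acceptor rhodium carbene into the ether-activated benzylic CH2 closes the dihydrofuran and the chiral carboxylate pocket sets C2 as R (cis product kinetically), after which DBU epimerises the acidic C3–H through the ester enolate to the thermodynamically favoured trans ester without touching C2 or the acyl-masked phenol.

Step 7
Reactants: 12 trans ester
Product: 13 4-[(2R,3S)-5-bromo-3-(hydroxymethyl)-7-methoxy-2,3-dihydrobenzofuran-2-yl]-2-methoxyphenol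
Conditions: LiAlH4 (3 equiv), THF, 0 °C; aq Rochelle salt
Reagents that add atoms: none
Why: Hydride reduction turns the unhindered ethyl ester into CH2OH before the hindered aryl pivalate is cleaved, so a free phenoxide never coexists with an epimerisable C3, the aryl bromide is inert at 0 °C, and the C3 descriptor changes from R to S only through CIP priorities.

Step 8
Reactants: 3 allyl (E)-ferulate; 13 bromodihydrobenzofuran
Product: 15 3-[(2R,3S)-2-(4-hydroxy-3-methoxyphenyl)-3-(hydroxymethyl)-7-methoxy-2,3-dihydrobenzofuran-5-yl]propyl (E)-ferulate (target), via alkylborane 14 (not isolated)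
Conditions: 3 (1.5 equiv), 9-BBN (0.5 M in THF, 2.1 equiv per 3), 0 °C to rt; then 3 M aq K3PO4, 13, Pd(OAc)2/SPhos (5/10 mol %), THF–DMF, 60 °C
Reagents that add atoms: 9-borabicyclo[3.3.1]nonane (9-BBN), B1C2CCCC1CCC2 (its atoms appear only in 14; only hydrogen stays in 15)
Why: 9-BBN first turns the phenol O–H of 3 into an O–B borinate with loss of H2 (a protection that the later aqueous base removes by itself) and then adds anti-Markovnikov, through the usual four-centre transition state, to the only monosubstituted and unconjugated C=C, so that boron sits on the terminal carbon of 14. After borate formation with aqueous K3PO4, Pd(0)/SPhos inserts into the single C(sp2)–Br bond at C5 of 13, the primary alkyl group moves from boron to palladium and reductive elimination forms the C5–CH2 bond; the closest known reaction type is the hydroboration/B-alkyl Suzuki–Miyaura fragment coupling. No ring is closed and no stereocentre is created: C2 and C3 are spectators, C3 no longer carries an acidifying group, and a reversible opening of the C2–O1 bond through the p-quinone methide could only re-close to the trans ring dictated by C3. The step needs chemoselectivity between two alkenes and an ester, which the substrate secures because the cinnamate C=C is 1,2-disubstituted and electron-poor and alkyl esters are reduced only very slowly by this bulky borane. It also needs the ester to survive palladium and base: the allyl ester is saturated before palladium is added, so no π-allyl ionisation is possible, and the ferulate phenoxide formed in the basic medium lowers the electrophilicity of its vinylogous carbonyl group. The bulky electron-rich ligand speeds oxidative addition at the donor-substituted ring and makes reductive elimination faster than β-hydride elimination.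

Compound list
1 | (E)-ferulic acid | COc1cc(/C=C/C(=O)O)ccc1O | starting material
2 | allyl bromide | C=CCBr | starting material
3 | allyl (E)-ferulate | COc1cc(/C=C/C(=O)OCC=C)ccc1O | intermediate
4 | vanillyl alcohol | COc1cc(CO)ccc1O | starting material
5 | 4-(hydroxymethyl)-2-methoxyphenyl pivalate | COc1cc(CO)ccc1OC(=O)C(C)(C)C | intermediate
6 | 4-bromo-2-methoxyphenol | COc1cc(Br)ccc1O | starting material
7 | 4-bromo-2-iodo-6-methoxyphenol | COc1cc(Br)cc(I)c1O | intermediate
8 | 4-[(4-bromo-2-iodo-6-methoxyphenoxy)methyl]-2-methoxyphenyl pivalate | COc1cc(COc2c(I)cc(Br)cc2OC)ccc1OC(=O)C(C)(C)C | intermediate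
9 | ethyl diazoacetate | CCOC(=O)C=[N+]=[N-] | starting material
10 | ethyl 2-[5-bromo-3-methoxy-2-{[3-methoxy-4-(pivaloyloxy)phenyl]methoxy}phenyl]-2-diazoacetate | CCOC(=O)C(=[N+]=[N-])c1cc(Br)cc(OC)c1OCc1ccc(OC(=O)C(C)(C)C)c(OC)c1 | intermediate
11 | ethyl (2R,3S)-5-bromo-7-methoxy-2-[3-methoxy-4-(pivaloyloxy)phenyl]-2,3-dihydrobenzofuran-3-carboxylate (cis, not isolated) | Brc1cc(OC)c2c(c1)[C@H](C(=O)OCC)[C@H](c1ccc(OC(=O)C(C)(C)C)c(OC)c1)O2 | intermediate
12 | ethyl (2R,3R)-5-bromo-7-methoxy-2-[3-methoxy-4-(pivaloyloxy)phenyl]-2,3-dihydrobenzofuran-3-carboxylate (trans) | Brc1cc(OC)c2c(c1)[C@@H](C(=O)OCC)[C@H](c1ccc(OC(=O)C(C)(C)C)c(OC)c1)O2 | intermediate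
13 | 4-[(2R,3S)-5-bromo-3-(hydroxymethyl)-7-methoxy-2,3-dihydrobenzofuran-2-yl]-2-methoxyphenol | Brc1cc(OC)c2c(c1)[C@@H](CO)[C@H](c1ccc(O)c(OC)c1)O2 | intermediate
14 | 3-(9-borabicyclo[3.3.1]nonan-9-yl)propyl (E)-ferulate, phenol bound as its 9-BBN borinate (not isolated) | COc1cc(/C=C/C(=O)OCCCB2C3CCCC2CCC3)ccc1OB1C2CCCC1CCC2 | intermediate
15 | 3-[(2R,3S)-2-(4-hydroxy-3-methoxyphenyl)-3-(hydroxymethyl)-7-methoxy-2,3-dihydrobenzofuran-5-yl]propyl (E)-ferulate, CNP0149450.1 | COc1cc(/C=C/C(=O)OCCCc2cc(OC)c3c(c2)[C@@H](CO)[C@H](c2ccc(O)c(OC)c2)O3)ccc1O | target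

Total step count: 8.
Longest linear sequence: 6 steps (4 → 5 → 8 → 10 → 12 → 13 → 15, steps 2, 4, 5, 6, 7, 8). The branch from 6 is equally long.

Steps most likely to fail

Step 8. Oxidative addition at the donor-substituted C5–Br bond may be sluggish. That would let protodeboronation or β-hydride elimination of the alkyl partner, slow reduction of the cinnamate by surplus borane, or hydrolysis of the ester by the aqueous base compete. The fallback is a nickel-catalysed reductive cross-electrophile coupling, which needs neither borane nor base. It sets out from 1 and 13. Ferulic acid 1 is alkylated at the carboxylate with excess 1,3-dibromopropane (KHCO3, DMF, rt) to 3-bromopropyl (E)-ferulate F1. F1 and 13 are then joined with NiI2, 4,4'-dimethoxy-2,2'-bipyridine, NaI, pyridine and Zn in DMPU at 60 °C. This forms the same C5–CH2 bond and comes back to the route at 15.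

Step 5. Coupling at the ortho-alkoxy-substituted C–I bond may be slow, and palladium-carbene decomposition of the diazo group may overtake product formation. The fallback separates C–C bond formation from installation of the diazo group. It sets out from 8. Negishi-type α-arylation with the Reformatsky reagent BrZnCH2CO2Et (Pd(dba)2/Q-Phos, THF, rt, selective for C–I) should give ethyl 2-[5-bromo-3-methoxy-2-{[3-methoxy-4-(pivaloyloxy)phenyl]methoxy}phenyl]acetate F2. Regitz diazo transfer (p-ABSA, DBU, MeCN, 0 °C to rt) comes back to the route at 10.

Step 6. The base treatment may erode enantiopurity through retro-oxa-Michael opening of the ester enolate, may cleave the pivalate, or may stop short of equilibrium. The fallback corrects C2 instead of C3 and uses no base. It sets out from 10.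
- The mirror-image catalyst Rh2(R-PTTL)4 (toluene, −60 °C) should give the cis ester with the final C3 configuration, ethyl (2S,3R)-5-bromo-7-methoxy-2-[3-methoxy-4-(pivaloyloxy)phenyl]-2,3-dihydrobenzofuran-3-carboxylate F3.
- LiAlH4 (THF, 0 °C) converts it into the cis alcohol 4-[(2S,3S)-5-bromo-3-(hydroxymethyl)-7-methoxy-2,3-dihydrobenzofuran-2-yl]-2-methoxyphenol F4.
- Catalytic CF3CO2H in CH2Cl2 at rt reversibly ionises the C2–O1 bond to the p-hydroxybenzyl cation. Re-closure anti to the C3 substituent gives the more stable trans ring, which comes back to the route at 13.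

Further compounds
F1 | step 8 | 3-bromopropyl (E)-ferulate | COc1cc(/C=C/C(=O)OCCCBr)ccc1O
F2 | step 5 | ethyl 2-[5-bromo-3-methoxy-2-{[3-methoxy-4-(pivaloyloxy)phenyl]methoxy}phenyl]acetate | CCOC(=O)Cc1cc(Br)cc(OC)c1OCc1ccc(OC(=O)C(C)(C)C)c(OC)c1
F3 | step 6 | ethyl (2S,3R)-5-bromo-7-methoxy-2-[3-methoxy-4-(pivaloyloxy)phenyl]-2,3-dihydrobenzofuran-3-carboxylate (cis) | Brc1cc(OC)c2c(c1)[C@@H](C(=O)OCC)[C@@H](c1ccc(OC(=O)C(C)(C)C)c(OC)c1)O2
F4 | step 6 | 4-[(2S,3S)-5-bromo-3-(hydroxymethyl)-7-methoxy-2,3-dihydrobenzofuran-2-yl]-2-methoxyphenol (cis) | Brc1cc(OC)c2c(c1)[C@@H](CO)[C@@H](c1ccc(O)c(OC)c1)O2
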